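**Plan**
1. Retrosynthetic cuts: the acyl groups on O3 and O4 are removed first. The 3β,4α-diol is then traced through the 3-ketone and the 3α,4α-cis-diol to a C3=C4 olefin, C15 to a coupling on the C4 enol triflate, and C12/C13 to two methyl additions on a C11 ester.
2. Enabling feature: in ring B the C8 ketone and the C7=C11 isopropylidene unit are together a hidden β-keto ester (ketone C8, ester carbon C11 on C7), and C5 is the α-carbon of a ring-A ketone at C4. C5–C6 and C7–C8 can therefore be cut at once. This leaves a C4–C5 enolate of ring A carrying a C9–C8 acetate arm on C10, and an acrylate as C6–C7–C11.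
3. Forward order: ring A is bought as 3-ethoxycyclohexenone and receives the arm C9–C8, then C14. Ring B closes in one anionic operation. Ring A is then oxygenated at C3/C4, ring B is unmasked, and the two esters go on last.
4. Stereochemistry: C10 comes from a copper-catalysed enantioselective methyl conjugate addition, and C5 from equilibration next to the C4 ketone (relay from C10). C4 comes from α-face osmylation opposite the axial C14 methyl, and C3 from axial hydride attack on the 3-ketone. C2' is bought with (R)-2-methylbutanoic acid.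

Key step: step 3

Numbering: eudesmane numbering is used throughout. Ring A is C1–C5 plus C10 and ring B is C5–C10. C11–C13 form the isopropylidene, C14 sits on C10 and C15 on C4. β is the face of C14. The target is 3S,4S,5R,10R,2'R, that is 3β-acyloxy, 4α-acetoxy, 4β-CH3, 5α-H, 10β-CH3.
Assumption 1: the sense of induction of the phosphoramidite on enone 5 cannot be predicted safely. L* stands for 6-{bis[(1S)-1-phenylethyl]amino}dibenzo[d,f][1,3,2]dioxaphosphepine or its (R,R) enantiomer, whichever delivers (R)-7; both are available.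
Assumption 2: (R)-2-methylbutanoic acid is taken as a commercial, enantiopure compound.

Step 1
Reactants: 1 methyl acetate; 2 3-ethoxycyclohex-2-en-1-one
Product: 5 methyl 2-(3-oxocyclohex-1-en-1-yl)acetate, via lithium enolate 3 (not isolated), via carbinol adduct 4 (not isolated)
Conditions: LiN(iPr)2 (commercial solution, 1.1 equiv), THF, −78 °C; 2, −78 °C; then 1 M HCl, THF, 0 °C → rt
Reagents that add atoms: water, O
Why: Stork–Danheiser sequence: enolate 3 adds 1,2 to the carbonyl of the vinylogous ester 2, and aqueous acid ionises carbinol 4 and hydrolyses its enol ether, so that the carbonyl is transposed and the C9–C8 acetate arm ends on the enone β-carbon (future C10); no stereocentre remains.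

Step 2
Reactants: 5 methyl 2-(3-oxocyclohex-1-en-1-yl)acetate
Product: 7 methyl 2-[(1R)-1-methyl-3-(trimethylsilyloxy)cyclohex-2-en-1-yl]acetate, via aluminium enolate 6 (not isolated)
Conditions: Me3Al (1.4 equiv), Cu(O2CC4H3S) (copper thiophene-2-carboxylate, monovalent copper, 2 mol %), L* (4 mol %), Et2O, −30 °C; then Me3SiOTf (1.5 equiv), −30 → 0 °C; Et3N, pentane, cold aq NaHCO3
Reagents that add atoms: trimethylaluminium, C[Al](C)C; trimethylsilyl trifluoromethanesulfonate, C[Si](C)(C)OS(=O)(=O)C(F)(F)F
Why: Copper-catalysed enantioselective conjugate addition of a trialkylaluminium to a β-substituted cyclohexenone, an established route to all-carbon quaternary centres: the phosphoramidite-bound methylcopper species discriminates the enone faces and sets C10 (R), the weakly basic Me3Al should spare the ester and the activated C9 methylene at low temperature, and O-silylation of aluminium enolate 6 locks the enol double bond between C4 and C5.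

Step 3
Reactants: 7 methyl 2-[(1R)-1-methyl-3-(trimethylsilyloxy)cyclohex-2-en-1-yl]acetate; 8 methyl acrylate
Product: 12 methyl (4aR,8aR)-3-hydroxy-4a-methyl-8-oxo-1,4,4a,5,6,7,8,8a-octahydronaphthalene-2-carboxylate (trans-fused C4 ketone; enolised C8 β-keto ester), via potassium enolate 9 (not isolated), via adduct enolate 10 (not isolated), via potassium salt 11 (not isolated)
Conditions: KOtBu (1.05 equiv), THF, −20 °C; 8 (1.05 equiv, slow addition), −78 → 0 °C; KOtBu (0.5 equiv), 0 °C → rt; 1 M HCl
Reagents that add atoms: none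
Why: tert-Butoxide attacks silicon of 7 and releases potassium enolate 9 with its double bond still between C4 and C5 and with the methyl ester intact (an alkyllithium would attack that ester); C5 of 9 adds to the β-carbon of 8 (bond C5–C6), the ester enolate 10 born at C7 attacks the pendant C8 ester (bond C7–C8), and methoxide leaves and deprotonates the product to the chelated salt 11, the thermodynamic sink. The closest known reaction type is the Michael-initiated ring closure of regiodefined enolates with acrylates (Michael–Dieckmann annulation), combined with the known alkoxide cleavage of silyl enol ethers. Ring B closes by a 6-exo-trig acyl substitution at C8. The only new stereocentre, C5, stays α to the C4 ketone and is equilibrated by the second portion of alkoxide to the trans ring fusion (H-5 anti to the C14 methyl), which is favoured because trigonal C4 and C8 spare the axial C14 methyl two of its syn-axial contacts, so that its configuration is relayed from C10. The step needs C-attack at the hindered C5 before the acrylate oligomerises and closure through C7 rather than C9: one equivalent of 8 added slowly in the cold and the fast intramolecular trap serve the first need, while the second is met because the Michael step places the charge on C7, C9 is neopentyl, and closure through C9 would give the more crowded enolate under reversible conditions. Acylation at C3 by either ester would give bridged β-diketones that cannot enolise at the bridgehead and therefore revert.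

Step 4
Reactants: 12 methyl (4aR,8aR)-3-hydroxy-4a-methyl-8-oxo-1,4,4a,5,6,7,8,8a-octahydronaphthalene-2-carboxylate
Product: 13 methyl (4aR,8aR)-3-(methoxymethoxy)-4a-methyl-8-oxo-1,4,4a,5,6,7,8,8a-octahydronaphthalene-2-carboxylate
Conditions: MOMCl (1.3 equiv), iPr2NEt (1.5 equiv), CH2Cl2, 0 °C → rt
Reagents that add atoms: chloromethyl methyl ether, COCCl
Why: O-alkylation of a fully enolised β-keto ester by the hard electrophile MOMCl (enol ether formation) masks C8 as a vinylogous carbonate that is inert to the bases, hydride and oxidants used next, while the amine base is too weak to touch the C4 ketone or C5.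

Step 5
Reactants: 13 methyl (4aR,8aR)-3-(methoxymethoxy)-4a-methyl-8-oxo-1,4,4a,5,6,7,8,8a-octahydronaphthalene-2-carboxylate
Product: 15 methyl (4aR,8aR)-3-(methoxymethoxy)-4a-methyl-8-(trifluoromethylsulfonyloxy)-1,4,4a,5,6,8a-hexahydronaphthalene-2-carboxylate (C3=C4 enol triflate), via potassium enolate 14 (not isolated)
Conditions: KN(SiMe3)2 (1.05 equiv), THF, −78 °C; PhNTf2 (1.1 equiv), −78 → 0 °C
Reagents that add atoms: N-phenylbis(trifluoromethanesulfonimide), O=S(=O)(N(c1ccccc1)S(=O)(=O)C(F)(F)F)C(F)(F)F
Why: Kinetic enolate formation and O-triflylation: the bulky amide removes a proton from the open C3 methylene rather than the tertiary C5–H beside quaternary C10, and PhNTf2 traps enolate 14 as the C3=C4 enol triflate, after which C5 can no longer epimerise.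

Step 6
Reactants: 15 methyl (4aR,8aR)-3-(methoxymethoxy)-4a-methyl-8-(trifluoromethylsulfonyloxy)-1,4,4a,5,6,8a-hexahydronaphthalene-2-carboxylate
Product: 16 methyl (4aR,8aR)-3-(methoxymethoxy)-4a,8-dimethyl-1,4,4a,5,6,8a-hexahydronaphthalene-2-carboxylate
Conditions: Me2Zn (1.5 equiv), Pd(PPh3)4 (5 mol %), THF, 0 °C → rt
Reagents that add atoms: dimethylzinc, C[Zn]C
Why: Negishi coupling of an alkenyl triflate (oxidative addition to zerovalent palladium, methyl transfer from zinc, reductive elimination) installs C15 on C4 with the double bond fixed at C3=C4, and Me2Zn does not attack the ester or the enol ether.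

Step 7
Reactants: 16 methyl (4aR,8aR)-3-(methoxymethoxy)-4a,8-dimethyl-1,4,4a,5,6,8a-hexahydronaphthalene-2-carboxylate
Product: 17 methyl (4aR,7R,8S,8aR)-7,8-dihydroxy-3-(methoxymethoxy)-4a,8-dimethyl-1,4,4a,5,6,7,8,8a-octahydronaphthalene-2-carboxylate (3α,4α-cis-diol)
Conditions: OsO4 (2 mol %), NMO (1.5 equiv), acetone/H2O, rt; aq Na2SO3
Reagents that add atoms: osmium tetroxide (catalytic oxygen carrier), O=[Os](=O)(=O)=O; N-methylmorpholine N-oxide, C[N+]1([O-])CCOCC1; water, O
Why: Catalytic syn-dihydroxylation: OsO4 should prefer the trisubstituted, unconjugated C3=C4 bond to the tetrasubstituted, ester-conjugated C7=C8 bond and approach from the α face because the axial C14 methyl, syn-axial to C4, covers the β face, which sets C4 (S; 4α-OH, 4β-CH3) and places a provisional 3α-hydroxyl.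

Step 8
Reactants: 17 methyl (4aR,7R,8S,8aR)-7,8-dihydroxy-3-(methoxymethoxy)-4a,8-dimethyl-1,4,4a,5,6,7,8,8a-octahydronaphthalene-2-carboxylate
Product: 18 methyl (4aR,8S,8aR)-8-hydroxy-3-(methoxymethoxy)-4a,8-dimethyl-7-oxo-1,4,4a,5,6,7,8,8a-octahydronaphthalene-2-carboxylate (3-oxo-4α-ol)
Conditions: IBX (1.5 equiv), DMSO, rt
Reagents that add atoms: none
Why: IBX oxidation of a secondary–tertiary 1,2-diol stops at the α-ketol without glycol cleavage and removes the wrongly configured C3 carbinol, while quaternary C4 cannot epimerise.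

Step 9
Reactants: 18 methyl (4aR,8S,8aR)-8-hydroxy-3-(methoxymethoxy)-4a,8-dimethyl-7-oxo-1,4,4a,5,6,7,8,8a-octahydronaphthalene-2-carboxylate
Product: 19 methyl (4aR,7S,8S,8aR)-7,8-dihydroxy-3-(methoxymethoxy)-4a,8-dimethyl-1,4,4a,5,6,7,8,8a-octahydronaphthalene-2-carboxylate (3β,4α-trans-diol)
Conditions: NaBH4, MeOH, −20 °C
Reagents that add atoms: none
Why: Borohydride reduction of a cyclohexanone next to a fully substituted carbon: the small hydride attacks axially from the α face, away from the axial 4β and 10β methyl groups, as with 4,4-disubstituted 3-oxo terpenoids, and gives the equatorial 3β-alcohol (C3 S, trans to the 4α-hydroxyl); the ester and the vinylogous carbonate are not reduced.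

Step 10
Reactants: 19 methyl (4aR,7S,8S,8aR)-7,8-dihydroxy-3-(methoxymethoxy)-4a,8-dimethyl-1,4,4a,5,6,7,8,8a-octahydronaphthalene-2-carboxylate
Product: 21 (3S,4S,5R,10R)-3,4-dihydroxyeudesm-7(11)-en-8-one, via tertiary carbinol 20 (not isolated)
Conditions: MeLi (6 equiv), THF, −78 → 0 °C; then 1 M HCl, THF, rt
Reagents that add atoms: methyllithium, [Li]C
Why: After deprotonation of both hydroxyls, double 1,2-addition of MeLi to the C11 ester brings in C12 and C13, and dilute acid ionises the tertiary allylic carbinol 20 with the push of the enol ether oxygen and strips the MOM group from the resulting oxocarbenium ion, the standard conversion of a β-alkoxy acrylate into an α-isopropylidene ketone; the unactivated 4α-hydroxyl is not ionised under these conditions.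

Step 11
Reactants: 21 (3S,4S,5R,10R)-3,4-dihydroxyeudesm-7(11)-en-8-one; 22 (R)-2-methylbutanoic acid
Product: 23 (3S,4S,5R,10R)-4-hydroxy-8-oxoeudesm-7(11)-en-3-yl (2R)-2-methylbutanoate
Conditions: 22 (1.2 equiv), DCC (1.2 equiv), DMAP (0.1 equiv), CH2Cl2, 0 °C → rt
Reagents that add atoms: none
Why: Steglich esterification acylates the secondary equatorial 3β-hydroxyl and leaves the tertiary 4α-hydroxyl alone; no C–O bond at C3 is broken, and low temperature with catalytic DMAP should keep C2' (R) of the acid intact.

Step 12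
Reactants: 23 (3S,4S,5R,10R)-4-hydroxy-8-oxoeudesm-7(11)-en-3-yl (2R)-2-methylbutanoate
Product: 24 (3S,4S,5R,10R)-4-acetoxy-8-oxoeudesm-7(11)-en-3-yl (2R)-2-methylbutanoate (CNP0111007.1)
Conditions: Ac2O (10 equiv), DMAP (1 equiv), Et3N, CH2Cl2, 40 °C
Reagents that add atoms: acetic anhydride, CC(=O)OC(C)=O
Why: DMAP-catalysed acetylation of a tertiary alcohol with excess anhydride under mild heating, feasible here because the 4α-hydroxyl is equatorial; the C4–O bond is retained, so no stereocentre changes, and the enone and the C3 ester tolerate the weakly basic medium.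

**Compound list**
1 | methyl acetate | COC(C)=O | starting material
2 | 3-ethoxycyclohex-2-en-1-one | CCOC1=CC(=O)CCC1 | starting material
3 | lithium 1-methoxyethen-1-olate (lithium enolate of methyl acetate) | [Li+].C=C([O-])OC | intermediate
4 | methyl 2-(3-ethoxy-1-hydroxycyclohex-2-en-1-yl)acetate (racemic carbinol, formed as its lithium alkoxide) | CCOC1=CC(O)(CC(=O)OC)CCC1 | intermediate
5 | methyl 2-(3-oxocyclohex-1-en-1-yl)acetate | COC(=O)CC1=CC(=O)CCC1 | intermediate
6 | methyl 2-[(1R)-3-(dimethylalumanyloxy)-1-methylcyclohex-2-en-1-yl]acetate (aluminium enolate) | COC(=O)C[C@@]1(C)CCCC(O[Al](C)C)=C1 | intermediate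
7 | methyl 2-[(1R)-1-methyl-3-(trimethylsilyloxy)cyclohex-2-en-1-yl]acetate | COC(=O)C[C@@]1(C)CCCC(O[Si](C)(C)C)=C1 | intermediate
8 | methyl acrylate | C=CC(=O)OC | starting material
9 | potassium (3R)-3-(2-methoxy-2-oxoethyl)-3-methylcyclohex-1-en-1-olate (C4–C5 enolate) | COC(=O)C[C@@]1(C)CCCC([O-])=C1.[K+] | intermediate
10 | potassium C7 ester enolate of methyl 3-[(2R)-2-(2-methoxy-2-oxoethyl)-2-methyl-6-oxocyclohexyl]propanoate (C5 epimers) | COC(=O)C[C@@]1(C)CCCC(=O)C1CC=C([O-])OC.[K+] | intermediate
11 | potassium salt of 12 | O=C1CCC[C@]2(C)CC([O-])=C(C(=O)OC)C[C@H]21.[K+] | intermediate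
12 | methyl (4aR,8aR)-3-hydroxy-4a-methyl-8-oxo-1,4,4a,5,6,7,8,8a-octahydronaphthalene-2-carboxylate | O=C1CCC[C@]2(C)CC(O)=C(C(=O)OC)C[C@H]21 | intermediate
13 | methyl (4aR,8aR)-3-(methoxymethoxy)-4a-methyl-8-oxo-1,4,4a,5,6,7,8,8a-octahydronaphthalene-2-carboxylate | O=C1CCC[C@]2(C)CC(OCOC)=C(C(=O)OC)C[C@H]21 | intermediate
14 | potassium C3–C4 enolate of 13 | [K+].[O-]C1=CCC[C@]2(C)CC(OCOC)=C(C(=O)OC)C[C@H]21 | intermediate
15 | methyl (4aR,8aR)-3-(methoxymethoxy)-4a-methyl-8-(trifluoromethylsulfonyloxy)-1,4,4a,5,6,8a-hexahydronaphthalene-2-carboxylate | O=S(=O)(OC1=CCC[C@]2(C)CC(OCOC)=C(C(=O)OC)C[C@H]21)C(F)(F)F | intermediate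
16 | methyl (4aR,8aR)-3-(methoxymethoxy)-4a,8-dimethyl-1,4,4a,5,6,8a-hexahydronaphthalene-2-carboxylate | CC1=CCC[C@]2(C)CC(OCOC)=C(C(=O)OC)C[C@H]21 | intermediate
17 | methyl (4aR,7R,8S,8aR)-7,8-dihydroxy-3-(methoxymethoxy)-4a,8-dimethyl-1,4,4a,5,6,7,8,8a-octahydronaphthalene-2-carboxylate | O[C@@H]1CC[C@]2(C)CC(OCOC)=C(C(=O)OC)C[C@H]2[C@]1(C)O | intermediate
18 | methyl (4aR,8S,8aR)-8-hydroxy-3-(methoxymethoxy)-4a,8-dimethyl-7-oxo-1,4,4a,5,6,7,8,8a-octahydronaphthalene-2-carboxylate | O=C1CC[C@]2(C)CC(OCOC)=C(C(=O)OC)C[C@H]2[C@]1(C)O | intermediate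
19 | methyl (4aR,7S,8S,8aR)-7,8-dihydroxy-3-(methoxymethoxy)-4a,8-dimethyl-1,4,4a,5,6,7,8,8a-octahydronaphthalene-2-carboxylate | O[C@H]1CC[C@]2(C)CC(OCOC)=C(C(=O)OC)C[C@H]2[C@]1(C)O | intermediate
20 | (3S,4S,5R,10R)-8-(methoxymethoxy)eudesm-7-ene-3,4,11-triol | O[C@H]1CC[C@]2(C)CC(OCOC)=C(C(C)(C)O)C[C@H]2[C@]1(C)O | intermediate
21 | (3S,4S,5R,10R)-3,4-dihydroxyeudesm-7(11)-en-8-one | O[C@H]1CC[C@]2(C)CC(=O)C(=C(C)C)C[C@H]2[C@]1(C)O | intermediate
22 | (R)-2-methylbutanoic acid | CC[C@@H](C)C(=O)O | starting material
23 | (3S,4S,5R,10R)-4-hydroxy-8-oxoeudesm-7(11)-en-3-yl (2R)-2-methylbutanoate | CC[C@@H](C)C(=O)O[C@H]1CC[C@]2(C)CC(=O)C(=C(C)C)C[C@H]2[C@]1(C)O | intermediate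
24 | (3S,4S,5R,10R)-4-acetoxy-8-oxoeudesm-7(11)-en-3-yl (2R)-2-methylbutanoate (CNP0111007.1) | CC[C@@H](C)C(=O)O[C@H]1CC[C@]2(C)CC(=O)C(=C(C)C)C[C@H]2[C@]1(C)OC(C)=O | target

Total step count: 12. Longest linear sequence: 12 steps (from 1 and 2 to 24).

**Steps most likely to fail**

Step 3. Oligomerisation of the acrylate, or proton exchange that moves the enolate from C5 to C3, may outrun C–C bond formation at the hindered, neopentyl C5. The fallback sets out from 7 (with 8) and comes back at 12. It forms the same two bonds in two separate stages and has no free enolate in the first. A TiCl4-promoted Mukaiyama–Michael addition of 7 to 8 (CH2Cl2, −78 °C) makes C5–C6. After aqueous work-up it gives the keto diester methyl 3-[(2R)-2-(2-methoxy-2-oxoethyl)-2-methyl-6-oxocyclohexyl]propanoate F1 as C5 epimers. A separate Dieckmann condensation (KOtBu, THF, 0 °C → rt, then 1 M HCl) closes C7–C8 through 11, equilibrates C5 and delivers 12.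

Step 2. The doubly activated C9 methylene of 5 may be deprotonated faster than methyl is transferred, or the catalyst may discriminate the enone faces poorly. The fallback exchanges the roles of the two C10 substituents and secures the absolute configuration by resolution. It sets out from 1 and comes back at 12.
- Enolate 3 (LiN(iPr)2, THF, −78 °C) is silylated with Me3SiCl to 1-methoxy-1-(trimethylsilyloxy)ethene F2.
- A Mukaiyama–Michael addition of F2 to commercial 3-methylcyclohex-2-en-1-one (CC1=CC(=O)CCC1; catalytic Me3SiOTf, CH2Cl2, −78 °C, pyridine quench) passes silicon to the enolate oxygen. It gives the racemic silyl enol ether methyl 2-[1-methyl-3-(trimethylsilyloxy)cyclohex-2-en-1-yl]acetate F3.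
- The conditions of step 3 lead through the racemic potassium enolate F4, the racemic adduct enolate F5 and the racemic potassium salt F6 to the racemic trans β-keto ester F7.
- Condensation with (R)-1-phenylethylamine (toluene, molecular sieves) gives two diastereomeric enamino esters, the (4aR,8aR) enamino ester F8 and the (4aS,8aS) enamino ester F9. These are separated by crystallisation or chromatography.
- Aqueous oxalic acid in THF hydrolyses F8 to 12.

Step 12. Acylation of the hindered tertiary hydroxyl may be sluggish. Forcing it may bring epimerisation at C2' or acyl scrambling between O3 and O4. The fallback reverses the order of the two acylations, so that the forcing step acts on a substrate without the sensitive ester. It sets out from 21 and comes back at 24.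
- Selective silylation of the secondary hydroxyl (Et3SiCl, imidazole, CH2Cl2, 0 °C) gives the 3-O-triethylsilyl ether F10.
- Prolonged acetylation (Ac2O, DMAP, Et3N, toluene, 60 °C) gives the silyl ether acetate F11.
- HF·pyridine in THF at 0 °C, an acidic medium that disfavours acetyl migration, frees the 4α-acetoxy-3β-alcohol F12.
- F12 is esterified at once with 22 (DCC, DMAP, CH2Cl2, 0 °C) to 24.

**Further compounds**
F1 | step 3 | methyl 3-[(2R)-2-(2-methoxy-2-oxoethyl)-2-methyl-6-oxocyclohexyl]propanoate (C5 epimers) | COC(=O)C[C@@]1(C)CCCC(=O)C1CCC(=O)OC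
F2 | step 2 | 1-methoxy-1-(trimethylsilyloxy)ethene | C=C(OC)O[Si](C)(C)C
F3 | step 2 | racemic methyl 2-[1-methyl-3-(trimethylsilyloxy)cyclohex-2-en-1-yl]acetate | COC(=O)CC1(C)CCCC(O[Si](C)(C)C)=C1
F4 | step 2 | racemic potassium 3-(2-methoxy-2-oxoethyl)-3-methylcyclohex-1-en-1-olate | COC(=O)CC1(C)CCCC([O-])=C1.[K+]
F5 | step 2 | racemic potassium C7 ester enolate of the Michael adduct | COC(=O)CC1(C)CCCC(=O)C1CC=C([O-])OC.[K+]
F6 | step 2 | racemic potassium salt of the trans β-keto ester | O=C1CCC[C@]2(C)CC([O-])=C(C(=O)OC)C[C@H]21.O=C1CCC[C@@]2(C)CC([O-])=C(C(=O)OC)C[C@@H]21.[K+].[K+]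
F7 | step 2 | racemic trans methyl 3-hydroxy-4a-methyl-8-oxo-1,4,4a,5,6,7,8,8a-octahydronaphthalene-2-carboxylate | O=C1CCC[C@]2(C)CC(O)=C(C(=O)OC)C[C@H]21.O=C1CCC[C@@]2(C)CC(O)=C(C(=O)OC)C[C@@H]21
F8 | step 2 | methyl (4aR,8aR)-4a-methyl-8-oxo-3-{[(1R)-1-phenylethyl]amino}-1,4,4a,5,6,7,8,8a-octahydronaphthalene-2-carboxylate | O=C1CCC[C@]2(C)CC(N[C@H](C)c3ccccc3)=C(C(=O)OC)C[C@H]21
F9 | step 2 | methyl (4aS,8aS)-4a-methyl-8-oxo-3-{[(1R)-1-phenylethyl]amino}-1,4,4a,5,6,7,8,8a-octahydronaphthalene-2-carboxylate | O=C1CCC[C@@]2(C)CC(N[C@H](C)c3ccccc3)=C(C(=O)OC)C[C@@H]21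
F10 | step 12 | (3S,4S,5R,10R)-4-hydroxy-3-(triethylsilyloxy)eudesm-7(11)-en-8-one | CC[Si](CC)(CC)O[C@H]1CC[C@]2(C)CC(=O)C(=C(C)C)C[C@H]2[C@]1(C)O
F11 | step 12 | (3S,4S,5R,10R)-8-oxo-3-(triethylsilyloxy)eudesm-7(11)-en-4-yl acetate | CC[Si](CC)(CC)O[C@H]1CC[C@]2(C)CC(=O)C(=C(C)C)C[C@H]2[C@]1(C)OC(C)=O
F12 | step 12 | (3S,4S,5R,10R)-3-hydroxy-8-oxoeudesm-7(11)-en-4-yl acetate | O[C@H]1CC[C@]2(C)CC(=O)C(=C(C)C)C[C@H]2[C@]1(C)OC(C)=O
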